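**Strategy.** Ring C of the flavanone is cut between the methylene C3 and the ketone carbon C4. Because C4 is an aryl ketone ortho to O1 on ring A, and C2 (the only stereocenter) carries O1 and ring B next to the C3 methylene, ring C is the hydroacylation adduct of a salicylaldehyde C–H bond across a 1,1-disubstituted aryl enol ether. A rhodium-catalysed enantioselective 6-endo hydroacylation therefore forms C3–C4, closes ring C at the ketone oxidation level and sets C2 in one operation. Its precursor is an achiral 2-(1-arylvinyloxy)benzaldehyde, assembled by C–O coupling of a MOM-protected phloroglucinaldehyde with the enol triflate of the prenylated chromene acetophenone (ring B).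

Key step: step 8

Remark on numbering: flavanone numbering is used for the target (ring C: O1, C2, C3, C4; ring A: C4a to C8a; ring B is the chromene unit on C2).

Assumption: the sense of induction of the bisphosphine in step 8 cannot be predicted with certainty for this substrate. Because 11 is achiral, the two ligand enantiomers give mirror-image results; the one that delivers (2S)-12 is fixed in a first screen.

**Step 1**
Reactants: 1 2,4,6-trihydroxybenzaldehyde
Product: 2 2-hydroxy-4,6-bis(methoxymethoxy)benzaldehyde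
Conditions: MOMCl (2.1 equiv), i-Pr2NEt, CH2Cl2, 0 °C to rt
Reagents that add atoms: chloromethyl methyl ether (MOMCl), COCCl
Why: Williamson-type O-alkylation (MOM protection) should take the 4-OH and one ortho-OH and leave the other ortho-OH, hydrogen-bonded to the formyl group, free as the future O1.

**Step 2**
Reactants: 3 1-(2,4-dihydroxyphenyl)ethanone
Product: 4 1-(5-bromo-2,4-dihydroxyphenyl)ethanone
Conditions: Br2 (1.0 equiv), AcOH, 15 °C
Reagents that add atoms: bromine, BrBr
Why: Electrophilic aromatic bromination should go to C5, para to the chelated 2-OH and ortho to the 4-OH and less hindered than C3, which marks the carbon that later carries the prenyl group.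

**Step 3**
Reactants: 4 1-(5-bromo-2,4-dihydroxyphenyl)ethanone
Product: 6 1-(8-bromo-5-hydroxy-2,2-dimethyl-2H-chromen-6-yl)ethanone, via ortho-quinone methide 5 (not isolated)
Conditions: 3-methylbut-2-enal, ethylenediammonium diacetate (cat.), xylene, 140 °C
Reagents that add atoms: 3-methylbut-2-enal (prenal), CC(C)=CC=O
Why: Amine-catalysed Knoevenagel-type condensation at C3, the only free position ortho to the 4-OH, gives ortho-quinone methide 5, whose oxa-6π electrocyclization through the non-chelated oxygen closes the 2,2-dimethylpyran ring.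

**Step 4**
Reactants: 6 1-(8-bromo-5-hydroxy-2,2-dimethyl-2H-chromen-6-yl)ethanone
Product: 7 1-[8-bromo-5-(methoxymethoxy)-2,2-dimethyl-2H-chromen-6-yl]ethanone
Conditions: MOMCl, K2CO3, acetone, reflux
Reagents that add atoms: chloromethyl methyl ether (MOMCl), COCCl
Why: Williamson-type MOM protection of the chelated phenol masks the acidic OH before the enolate and cross-coupling steps.

**Step 5**
Reactants: 7 1-[8-bromo-5-(methoxymethoxy)-2,2-dimethyl-2H-chromen-6-yl]ethanone
Product: 8 1-[5-(methoxymethoxy)-2,2-dimethyl-8-(3-methylbut-2-en-1-yl)-2H-chromen-6-yl]ethanone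
Conditions: tributyl(3-methylbut-2-en-1-yl)stannane, Pd(PPh3)4 (cat.), DMF, 100 °C
Reagents that add atoms: tributyl(3-methylbut-2-en-1-yl)stannane, CCCC[Sn](CCCC)(CCCC)CC=C(C)C
Why: Stille cross-coupling of the aryl bromide under zerovalent palladium catalysis should install the C-prenyl group, predominantly as the linear isomer.

**Step 6**
Reactants: 8 1-[5-(methoxymethoxy)-2,2-dimethyl-8-(3-methylbut-2-en-1-yl)-2H-chromen-6-yl]ethanone
Product: 10 1-[5-(methoxymethoxy)-2,2-dimethyl-8-(3-methylbut-2-en-1-yl)-2H-chromen-6-yl]ethenyl trifluoromethanesulfonate, via potassium enolate 9 (not isolated)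
Conditions: KN(SiMe3)2, THF, −78 °C; then PhNTf2, −78 to 0 °C; filtered through Et3N-deactivated silica and used at once
Reagents that add atoms: N-phenyl-bis(trifluoromethanesulfonimide), O=S(=O)(N(c1ccccc1)S(=O)(=O)C(F)(F)F)C(F)(F)F
Why: Kinetic deprotonation of the methyl ketone and O-sulfonylation of potassium enolate 9 (enol triflate formation) should give the 1-arylvinyl triflate, which is used directly because electron-rich α-aryl enol triflates hydrolyse easily.

**Step 7**
Reactants: 2 2-hydroxy-4,6-bis(methoxymethoxy)benzaldehyde; 10 1-[5-(methoxymethoxy)-2,2-dimethyl-8-(3-methylbut-2-en-1-yl)-2H-chromen-6-yl]ethenyl trifluoromethanesulfonate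
Product: 11 2-({1-[5-(methoxymethoxy)-2,2-dimethyl-8-(3-methylbut-2-en-1-yl)-2H-chromen-6-yl]ethenyl}oxy)-4,6-bis(methoxymethoxy)benzaldehyde
Conditions: Pd2(dba)3 (cat.), 2-(di-tert-butylphosphino)biphenyl, K3PO4, toluene, 90 °C
Reagents that add atoms: none
Why: Palladium-catalysed C–O cross-coupling of an enol triflate with a phenol (Buchwald–Hartwig-type etherification with a bulky biaryl monophosphine) should join the ring A oxygen O1 to the future C2 and leave the non-enolizable aldehyde untouched.

**Step 8**
Reactants: 11 2-({1-[5-(methoxymethoxy)-2,2-dimethyl-8-(3-methylbut-2-en-1-yl)-2H-chromen-6-yl]ethenyl}oxy)-4,6-bis(methoxymethoxy)benzaldehyde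
Product: 12 (2S)-5,7-bis(methoxymethoxy)-2-[5-(methoxymethoxy)-2,2-dimethyl-8-(3-methylbut-2-en-1-yl)-2H-chromen-6-yl]-2,3-dihydro-4H-chromen-4-one
Conditions: [Rh(cod)Cl]2 (cat.), DTBM-SEGPHOS (enantiomer chosen for the C2 configuration of 12), Na[B(3,5-(CF3)2C6H3)4], 1,2-dichloroethane, 60 °C
Reagents that add atoms: none
Why: Proposed new method: oxidative addition of the formyl C–H bond of 11 to the cationic monovalent rhodium bisphosphine complex gives an acyl rhodium hydride (trivalent rhodium); the tethered 1,1-disubstituted enol ether then inserts into Rh–H with hydride going to C2 and rhodium to the terminal C3, and C–C reductive elimination from the seven-membered acyl alkyl rhodacycle forms the C3–C4 bond and closes ring C. The closest known reaction type is the rhodium-catalysed enantioselective intramolecular hydroacylation of 1,1-disubstituted alkenes in 2-(1-substituted vinyl)benzaldehydes and 2-(2-substituted allyl)benzaldehydes, which gives 3-substituted indanones and tetralones by the same endo mode; an aryl enol ether as the alkene and an oxygen atom in the tether are the new elements. The ring closes in a 6-endo-trig mode with respect to the C2=C3 alkene. The single stereocenter C2 is set by the chiral bisphosphine, which selects the enantiotopic alkene face for hydride delivery; 11 is achiral, so control is by the catalyst alone. The step needs endo regioselectivity over the 5-exo path to a 2-aryl-2-methylbenzofuran-3-one and must outrun decarbonylation; the fully substituted C2, which disfavours a tertiary alkyl rhodium, and chelation of rhodium by O1 and the ortho MOM ether should secure both, while the chromene and prenyl alkenes are not tethered to the acyl group and should stay out.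

**Step 9**
Reactants: 12 (2S)-5,7-bis(methoxymethoxy)-2-[5-(methoxymethoxy)-2,2-dimethyl-8-(3-methylbut-2-en-1-yl)-2H-chromen-6-yl]-2,3-dihydro-4H-chromen-4-one
Product: 13 (2S)-5,7-dihydroxy-2-[5-hydroxy-2,2-dimethyl-8-(3-methylbut-2-en-1-yl)-2H-chromen-6-yl]-2,3-dihydro-4H-chromen-4-one
Conditions: 3 M aq HCl, MeOH–THF, 40 °C
Reagents that add atoms: none
Why: Acid-catalysed acetal cleavage (transacetalization to methanol) should remove the three MOM groups under conditions mild enough to leave the chromene, the prenyl group and C2, which epimerizes only through ring opening, unchanged.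

**Compound list**
1 | 2,4,6-trihydroxybenzaldehyde | O=Cc1c(O)cc(O)cc1O | starting material
2 | 2-hydroxy-4,6-bis(methoxymethoxy)benzaldehyde | COCOc1cc(O)c(C=O)c(OCOC)c1 | intermediate
3 | 1-(2,4-dihydroxyphenyl)ethanone | CC(=O)c1ccc(O)cc1O | starting material
4 | 1-(5-bromo-2,4-dihydroxyphenyl)ethanone | CC(=O)c1cc(Br)c(O)cc1O | intermediate
5 | 4-acetyl-6-bromo-3-hydroxy-2-(3-methylbut-2-en-1-ylidene)cyclohexa-3,5-dien-1-one (ortho-quinone methide) | CC(=O)C1=C(O)C(=CC=C(C)C)C(=O)C(Br)=C1 | intermediate
6 | 1-(8-bromo-5-hydroxy-2,2-dimethyl-2H-chromen-6-yl)ethanone | CC(=O)c1cc(Br)c2OC(C)(C)C=Cc2c1O | intermediate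
7 | 1-[8-bromo-5-(methoxymethoxy)-2,2-dimethyl-2H-chromen-6-yl]ethanone | CC(=O)c1cc(Br)c2OC(C)(C)C=Cc2c1OCOC | intermediate
8 | 1-[5-(methoxymethoxy)-2,2-dimethyl-8-(3-methylbut-2-en-1-yl)-2H-chromen-6-yl]ethanone | CC(=O)c1cc(CC=C(C)C)c2OC(C)(C)C=Cc2c1OCOC | intermediate
9 | potassium 1-[5-(methoxymethoxy)-2,2-dimethyl-8-(3-methylbut-2-en-1-yl)-2H-chromen-6-yl]ethen-1-olate (potassium enolate) | [K+].C=C([O-])c1cc(CC=C(C)C)c2OC(C)(C)C=Cc2c1OCOC | intermediate
10 | 1-[5-(methoxymethoxy)-2,2-dimethyl-8-(3-methylbut-2-en-1-yl)-2H-chromen-6-yl]ethenyl trifluoromethanesulfonate | C=C(OS(=O)(=O)C(F)(F)F)c1cc(CC=C(C)C)c2OC(C)(C)C=Cc2c1OCOC | intermediate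
11 | 2-({1-[5-(methoxymethoxy)-2,2-dimethyl-8-(3-methylbut-2-en-1-yl)-2H-chromen-6-yl]ethenyl}oxy)-4,6-bis(methoxymethoxy)benzaldehyde (achiral) | C=C(Oc1cc(OCOC)cc(OCOC)c1C=O)c1cc(CC=C(C)C)c2OC(C)(C)C=Cc2c1OCOC | intermediate
12 | (2S)-5,7-bis(methoxymethoxy)-2-[5-(methoxymethoxy)-2,2-dimethyl-8-(3-methylbut-2-en-1-yl)-2H-chromen-6-yl]-2,3-dihydro-4H-chromen-4-one | CC(C)=CCc1cc([C@@H]2CC(=O)c3c(OCOC)cc(OCOC)cc3O2)c(OCOC)c2c1OC(C)(C)C=C2 | intermediate
13 | (2S)-5,7-dihydroxy-2-[5-hydroxy-2,2-dimethyl-8-(3-methylbut-2-en-1-yl)-2H-chromen-6-yl]-2,3-dihydro-4H-chromen-4-one | CC(C)=CCc1cc([C@@H]2CC(=O)c3c(O)cc(O)cc3O2)c(O)c2c1OC(C)(C)C=C2 | target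

**Total step count:** 9

**Longest linear sequence:** 8 steps (3 → 4 → 6 → 7 → 8 → 10 → 11 → 12 → 13; steps 2 to 9)

**Steps most likely to fail**

Step 8 (bears the label). Possible failure processes:
- insertion of the enol ether into Rh–H with the opposite regiochemistry (rhodium to C2), followed by exo ring closure;
- decarbonylation of the acyl rhodium hydride;
- β-aryloxy elimination from the C3-bound alkyl rhodium;
- Lewis-acid-induced hydrolysis of the enol ether;
- insufficient facial discrimination at C2.

The fallback uses known chemistry, sets out from 10 and 2, and comes back at 12. Elimination of triflate from 10 with LiN(i-Pr)2 (THF, −78 °C) should give the terminal alkyne 6-ethynyl-5-(methoxymethoxy)-2,2-dimethyl-8-(3-methylbut-2-en-1-yl)-2H-chromene F1. Phenol-directed rhodium-catalysed intermolecular hydroacylation of this alkyne with salicylaldehyde 2 ([Rh(cod)Cl]2, Fe(C5H4PPh2)2, Na2CO3, toluene, 110 °C) should give the linear 2'-hydroxychalcone (2E)-1-[2-hydroxy-4,6-bis(methoxymethoxy)phenyl]-3-[5-(methoxymethoxy)-2,2-dimethyl-8-(3-methylbut-2-en-1-yl)-2H-chromen-6-yl]prop-2-en-1-one F2. Enantioselective intramolecular oxa-Michael addition of its free phenol under a cinchona-alkaloid-derived bifunctional thiourea catalyst (toluene, rt; catalyst pseudo-enantiomer chosen for the (S) product, enrichment by crystallization if needed) then closes ring C at O1–C2 and should give 12.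

Step 7. Possible failure processes:
- sulfonyl transfer from the enol triflate to the phenoxide (S–O cleavage);
- slow C–O reductive elimination from a hindered alkenyl palladium aryloxide;
- hydrolysis of the labile enol triflate before coupling.

The fallback sets out from 8 and comes back at 11. Condensation of 8 with hydrazine hydrate (EtOH, reflux) should give 1-[5-(methoxymethoxy)-2,2-dimethyl-8-(3-methylbut-2-en-1-yl)-2H-chromen-6-yl]ethanone hydrazone F3. Barton iodination (I2, 1,1,3,3-tetramethylguanidine, THF, 0 °C to rt) should give the more robust vinyl iodide 6-(1-iodoethenyl)-5-(methoxymethoxy)-2,2-dimethyl-8-(3-methylbut-2-en-1-yl)-2H-chromene F4. Ullmann-type coupling of this iodide with phenol 2 under monovalent copper catalysis (CuI, N,N-dimethylglycine, Cs2CO3, 1,4-dioxane, 90 °C) should give 11.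

Step 5. Possible failure processes:
- slow oxidative addition into the electron-rich aryl bromide;
- γ-transfer of the allyl group from tin, leaking to the 1,1-dimethylallyl isomer;
- protodebromination.

The fallback sets out from 3 and comes back at 8, and replaces halogenation and cross-coupling by a sigmatropic relay. Chromenylation of 3 with 3-methylbut-2-enal (ethylenediammonium diacetate, xylene, 140 °C) should give 1-(5-hydroxy-2,2-dimethyl-2H-chromen-6-yl)ethanone F5. O-Prenylation (1-bromo-3-methylbut-2-ene, K2CO3, acetone, reflux) should give 1-{2,2-dimethyl-5-[(3-methylbut-2-en-1-yl)oxy]-2H-chromen-6-yl}ethanone F6. Thermal para-Claisen–Cope rearrangement (N,N-diethylaniline, 200 °C), with both ortho positions blocked, should move the prenyl group to C8 and give 1-[5-hydroxy-2,2-dimethyl-8-(3-methylbut-2-en-1-yl)-2H-chromen-6-yl]ethanone F7. MOM protection as in step 4 then gives 8.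

**Further compounds**
F1 | step 8 | 6-ethynyl-5-(methoxymethoxy)-2,2-dimethyl-8-(3-methylbut-2-en-1-yl)-2H-chromene | C#Cc1cc(CC=C(C)C)c2OC(C)(C)C=Cc2c1OCOC
F2 | step 8 | (2E)-1-[2-hydroxy-4,6-bis(methoxymethoxy)phenyl]-3-[5-(methoxymethoxy)-2,2-dimethyl-8-(3-methylbut-2-en-1-yl)-2H-chromen-6-yl]prop-2-en-1-one | COCOc1cc(O)c(C(=O)/C=C/c2cc(CC=C(C)C)c3OC(C)(C)C=Cc3c2OCOC)c(OCOC)c1
F3 | step 7 | 1-[5-(methoxymethoxy)-2,2-dimethyl-8-(3-methylbut-2-en-1-yl)-2H-chromen-6-yl]ethanone hydrazone | NN=C(C)c1cc(CC=C(C)C)c2OC(C)(C)C=Cc2c1OCOC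
F4 | step 7 | 6-(1-iodoethenyl)-5-(methoxymethoxy)-2,2-dimethyl-8-(3-methylbut-2-en-1-yl)-2H-chromene | C=C(I)c1cc(CC=C(C)C)c2OC(C)(C)C=Cc2c1OCOC
F5 | step 5 | 1-(5-hydroxy-2,2-dimethyl-2H-chromen-6-yl)ethanone | CC(=O)c1ccc2OC(C)(C)C=Cc2c1O
F6 | step 5 | 1-{2,2-dimethyl-5-[(3-methylbut-2-en-1-yl)oxy]-2H-chromen-6-yl}ethanone | CC(=O)c1ccc2OC(C)(C)C=Cc2c1OCC=C(C)C
F7 | step 5 | 1-[5-hydroxy-2,2-dimethyl-8-(3-methylbut-2-en-1-yl)-2H-chromen-6-yl]ethanone | CC(=O)c1cc(CC=C(C)C)c2OC(C)(C)C=Cc2c1O
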